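**Plan**
- Retrosynthesis: the two phenols go back to benzyl ethers, C7'H2 to a 1,3-dithiane carbon and C5H2 to a C5 menthyl acetal; then C3–C7 and C4–C7' are cut together, giving a chiral butenolide, a lithiated aryl dithiane and a benzylic bromide.
- Enabling feature: in the lactone ring O1–C2(=O)–C3–C4–C5, C3 and C4 are the α- and β-carbons of a 2(5H)-furanone, each carries exactly one arylmethyl arm (C7 on C3, C7' on C4), and C5 is a bare CH2 that can hold a temporary alkoxy group.
- Forward: the five-membered ring exists from step 1 (furfural photo-oxygenation) and is never built again. Step 8 joins C4–C7' and then C3–C7 in one flask; steps 9–10 remove sulfur and benzyl groups and exchange C5–OMenthyl for C5–H2 by ring opening, reduction and relactonisation.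
- Stereochemistry: (−)-menthol fixes C5 (5R epimer by crystallisation), C5 directs C4 (anti), C4 directs C3 (anti); C5 is then erased, leaving (3R,4R) with trans arms.

Key step: step 8

Assumption: W-2 Raney nickel under hydrogen is taken to cleave aryl benzyl ethers once the thioacetal sulfur has been consumed, so sulfur removal and O-debenzylation are run as one operation.

**Route**

Step 1
Reactants: 1 furfural
Product: 2 5-hydroxy-2(5H)-furanone (racemic cyclic hemiacetal)
Conditions: O2, hν (visible), rose bengal (cat.), MeOH, rt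
Reagents that add atoms: oxygen (singlet oxygen formed in situ), O=O
Why: Dye-sensitised singlet-oxygen [4+2] cycloaddition to the furan gives a 2,5-endoperoxide whose methanolysis expels the formyl carbon as methyl formate and leaves the pseudo-acid, a standard furan photo-oxygenation.

Step 2
Reactants: 2 5-hydroxy-2(5H)-furanone; 3 (−)-menthol
Product: 5 (5R)-5-[(1R,2S,5R)-menthyloxy]-2(5H)-furanone, via 5S epimer 4 (not isolated)
Conditions: CSA (cat.), toluene, reflux (Dean–Stark); crystallisation from petroleum ether, −20 °C, mother liquor re-equilibrated with cat. acid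
Reagents that add atoms: none
Why: Acid-catalysed acetalisation of the cyclic hemiacetal gives both C5 epimers, and because acid equilibrates the acetal centre through the acyloxycarbenium ion, crystallisation of the 5R epimer should drain the 5S epimer into 5 (crystallisation-induced diastereomer transformation), C5 being set by the menthol stereocentres.

Step 3
Reactants: 6 syringaldehyde; 7 benzyl bromide
Product: 8 4-benzyloxy-3,5-dimethoxybenzaldehyde
Conditions: K2CO3, DMF, 60 °C
Reagents that add atoms: none
Why: Williamson O-alkylation of the acidic para-formyl phenoxide with a reactive benzylic halide, which tolerates the two flanking methoxy groups.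

Step 4
Reactants: 8 4-benzyloxy-3,5-dimethoxybenzaldehyde; 9 1,3-propanedithiol
Product: 10 2-(4-benzyloxy-3,5-dimethoxyphenyl)-1,3-dithiane
Conditions: BF3·OEt2 (cat.), CH2Cl2, 0 °C → rt
Reagents that add atoms: none
Why: Lewis-acid-catalysed dithioacetalisation of an aromatic aldehyde, where a catalytic amount of BF3 at low temperature should leave the aryl benzyl ether alone.

Step 5
Reactants: 11 vanillin; 7 benzyl bromide
Product: 12 4-benzyloxy-3-methoxybenzaldehyde
Conditions: K2CO3, DMF, 60 °C
Reagents that add atoms: none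
Why: Williamson O-benzylation of the vanillin phenoxide, as in step 3.

Step 6
Reactants: 12 4-benzyloxy-3-methoxybenzaldehyde
Product: 13 4-benzyloxy-3-methoxybenzyl alcohol
Conditions: NaBH4, MeOH, 0 °C
Reagents that add atoms: none
Why: Borohydride reduction of an aryl aldehyde to the benzylic alcohol, with nothing else reducible present.

Step 7
Reactants: 13 4-benzyloxy-3-methoxybenzyl alcohol
Product: 14 4-benzyloxy-3-methoxybenzyl bromide
Conditions: PBr3, Et2O, 0 °C; used promptly
Reagents that add atoms: phosphorus tribromide, BrP(Br)Br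
Why: Bromide displaces the primary benzylic alcohol through its bromophosphite ester; the product ionises easily and is therefore taken straight into step 8.

Step 8
Reactants: 10 2-(4-benzyloxy-3,5-dimethoxyphenyl)-1,3-dithiane; 5 (5R)-5-[(1R,2S,5R)-menthyloxy]-2(5H)-furanone; 14 4-benzyloxy-3-methoxybenzyl bromide
Product: 17 (3R,4R,5R)-3-(4-benzyloxy-3-methoxybenzyl)-4-[2-(4-benzyloxy-3,5-dimethoxyphenyl)-1,3-dithian-2-yl]-5-[(1R,2S,5R)-menthyloxy]dihydrofuran-2(3H)-one, via 2-lithio-2-aryl-1,3-dithiane 15 (not isolated), via lithium lactone enolate 16 (not isolated)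
Conditions: 10, n-BuLi, THF, −78 → −20 °C; 5, THF, −78 °C; then 14, DMPU, −78 °C → rt; aq. NH4Cl
Reagents that add atoms: none
Why: n-BuLi removes the dithiane C2–H of 10 to give the sulfur-stabilised benzylic carbanion 15, which adds in conjugate fashion to C4 of butenolide 5 and leaves lithium enolate 16; the enolate is then C-benzylated at C3 by the reactive p-alkoxybenzylic bromide 14 in an SN2 step assisted by DMPU. The closest known reaction type is the tandem Michael addition–enolate alkylation of 5-alkoxy-2(5H)-furanones with 2-aryl-2-lithio-1,3-dithianes and benzylic halides. No ring closes: the lactone ring of 5 is carried through as the pseudo-ester of a 4-oxo acid while two acyclic C–C bonds, C4–C7' and C3–C7, are formed. C4 is controlled by the C5 menthyloxy group, the carbanion entering anti to it (4R), and C3 is controlled by the new bulky C4 dithianyl group, the bromide entering anti to it (3R), so the two arms end up trans. The step needs 1,4- over 1,2-addition, which the soft, hindered carbanion secures, and C-alkylation without retro-Michael loss of the dithiane, which the reactive benzylic bromide and the low temperature secure. The two near-identical aryl groups cannot be exchanged because the syringyl unit enters as the nucleophile and the guaiacyl unit as the electrophile.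

Step 9
Reactants: 17 tandem adduct
Product: 19 (3R,4R,5R)-4-(4-hydroxy-3,5-dimethoxybenzyl)-3-(4-hydroxy-3-methoxybenzyl)-5-[(1R,2S,5R)-menthyloxy]dihydrofuran-2(3H)-one, via desulfurised bis-benzyl ether 18 (not isolated)
Conditions: Raney Ni (W-2, neutral-washed, large excess), EtOH–THF, reflux; then fresh Raney Ni, H2 (1 atm), rt → 50 °C
Reagents that add atoms: none
Why: Raney nickel hydrogenolyses both C–S bonds (Mozingo-type desulfurisation) to leave C7'H2, and once the sulfur is bound fresh W-2 nickel under hydrogen should cleave both aryl benzyl ethers, while the lactone, the acetal and the three ring stereocentres are not addressed.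

Step 10
Reactants: 19 bis-phenol menthyloxy lactone
Product: 22 (3R,4R)-4-(4-hydroxy-3,5-dimethoxybenzyl)-3-(4-hydroxy-3-methoxybenzyl)dihydrofuran-2(3H)-one (target), via oxo carboxylate 20 (not isolated), via hydroxy acid 21 (not isolated)
Conditions: NaBH4 (excess), then aq. KOH, EtOH, 0 °C → rt, under argon; hexane wash to remove menthol; 2 M HCl to pH 1, rt
Reagents that add atoms: potassium hydroxide, [K+].[OH-] (its oxygen enters the carboxylate and is retained in part as the lactone C=O oxygen)
Why: Hydroxide opens the pseudo-ester to the γ-oxo carboxylate with loss of menthoxide, borohydride already present reduces the aldehyde as it is released, and acidification lactonises the γ-hydroxy acid, so C5 becomes CH2 while C3 and C4 are not touched and stay 3R,4R.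

**Compound list**

1 | furfural | O=Cc1ccco1 | starting material
2 | 5-hydroxy-2(5H)-furanone (racemic) | O=C1C=CC(O)O1 | intermediate
3 | (−)-menthol, (1R,2S,5R) | C[C@@H]1CC[C@H]([C@@H](C1)O)C(C)C | starting material
4 | (5S)-5-[(1R,2S,5R)-menthyloxy]-2(5H)-furanone | O=C1C=C[C@@H](O[C@@H]2C[C@H](C)CC[C@H]2C(C)C)O1 | intermediate (not isolated)
5 | (5R)-5-[(1R,2S,5R)-menthyloxy]-2(5H)-furanone | O=C1C=C[C@H](O[C@@H]2C[C@H](C)CC[C@H]2C(C)C)O1 | intermediate
6 | syringaldehyde | COc1cc(C=O)cc(OC)c1O | starting material
7 | benzyl bromide | BrCc1ccccc1 | starting material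
8 | 4-benzyloxy-3,5-dimethoxybenzaldehyde | COc1cc(C=O)cc(OC)c1OCc1ccccc1 | intermediate
9 | 1,3-propanedithiol | SCCCS | starting material
10 | 2-(4-benzyloxy-3,5-dimethoxyphenyl)-1,3-dithiane | COc1cc(C2SCCCS2)cc(OC)c1OCc1ccccc1 | intermediate
11 | vanillin | COc1cc(C=O)ccc1O | starting material
12 | 4-benzyloxy-3-methoxybenzaldehyde | COc1cc(C=O)ccc1OCc1ccccc1 | intermediate
13 | 4-benzyloxy-3-methoxybenzyl alcohol | COc1cc(CO)ccc1OCc1ccccc1 | intermediate
14 | 4-benzyloxy-3-methoxybenzyl bromide | COc1cc(CBr)ccc1OCc1ccccc1 | intermediate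
15 | 2-(4-benzyloxy-3,5-dimethoxyphenyl)-2-lithio-1,3-dithiane | [Li]C1(SCCCS1)c1cc(OC)c(OCc2ccccc2)c(OC)c1 | intermediate (not isolated)
16 | lithium enolate of (4R,5R)-4-[2-(4-benzyloxy-3,5-dimethoxyphenyl)-1,3-dithian-2-yl]-5-[(1R,2S,5R)-menthyloxy]dihydrofuran-2(3H)-one | [Li]OC1=C[C@@H](C2(SCCCS2)c2cc(OC)c(OCc3ccccc3)c(OC)c2)[C@H](O[C@@H]2C[C@H](C)CC[C@H]2C(C)C)O1 | intermediate (not isolated)
17 | (3R,4R,5R)-3-(4-benzyloxy-3-methoxybenzyl)-4-[2-(4-benzyloxy-3,5-dimethoxyphenyl)-1,3-dithian-2-yl]-5-[(1R,2S,5R)-menthyloxy]dihydrofuran-2(3H)-one | COc1cc(C[C@H]2C(=O)O[C@@H](O[C@@H]3C[C@H](C)CC[C@H]3C(C)C)[C@@H]2C2(SCCCS2)c2cc(OC)c(OCc3ccccc3)c(OC)c2)ccc1OCc1ccccc1 | intermediate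
18 | (3R,4R,5R)-3-(4-benzyloxy-3-methoxybenzyl)-4-(4-benzyloxy-3,5-dimethoxybenzyl)-5-[(1R,2S,5R)-menthyloxy]dihydrofuran-2(3H)-one | COc1cc(C[C@H]2C(=O)O[C@@H](O[C@@H]3C[C@H](C)CC[C@H]3C(C)C)[C@@H]2Cc2cc(OC)c(OCc3ccccc3)c(OC)c2)ccc1OCc1ccccc1 | intermediate (not isolated)
19 | (3R,4R,5R)-4-(4-hydroxy-3,5-dimethoxybenzyl)-3-(4-hydroxy-3-methoxybenzyl)-5-[(1R,2S,5R)-menthyloxy]dihydrofuran-2(3H)-one | COc1cc(C[C@H]2C(=O)O[C@@H](O[C@@H]3C[C@H](C)CC[C@H]3C(C)C)[C@@H]2Cc2cc(OC)c(O)c(OC)c2)ccc1O | intermediate
20 | tripotassium salt (carboxylate and both phenoxides) of (2R,3R)-3-(4-hydroxy-3,5-dimethoxybenzyl)-2-(4-hydroxy-3-methoxybenzyl)-4-oxobutanoic acid | [K+].[K+].[K+].COc1cc(C[C@@H](C(=O)[O-])[C@H](C=O)Cc2cc(OC)c([O-])c(OC)c2)ccc1[O-] | intermediate (not isolated)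
21 | (2R,3R)-4-hydroxy-3-(4-hydroxy-3,5-dimethoxybenzyl)-2-(4-hydroxy-3-methoxybenzyl)butanoic acid | COc1cc(C[C@@H](C(=O)O)[C@H](CO)Cc2cc(OC)c(O)c(OC)c2)ccc1O | intermediate (not isolated)
22 | (3R,4R)-4-(4-hydroxy-3,5-dimethoxybenzyl)-3-(4-hydroxy-3-methoxybenzyl)dihydrofuran-2(3H)-one | COc1cc(C[C@H]2C(=O)OC[C@@H]2Cc2cc(OC)c(O)c(OC)c2)ccc1O | target

**Count and risks**

Total step count: 10. Longest linear sequence: 6 steps (steps 5, 6, 7, 8, 9, 10, from vanillin 11 to 22).

Steps most likely to fail:

1. Step 8. The hindered enolate may alkylate slowly, which would allow retro-Michael loss of the dithiane anion, proton transfer or O-alkylation, and the labile benzylic bromide may decompose before it is captured. The fallback sets out from enolate 16, generated from 10 and 5 as in step 8, and returns at 17. Aldehyde 12 is added in place of bromide 14 (THF, −78 °C), and the tandem Michael–aldol reaction, again anti to the C4 group, should give (3S,4R,5R)-3-[(4-benzyloxy-3-methoxyphenyl)(hydroxy)methyl]-4-[2-(4-benzyloxy-3,5-dimethoxyphenyl)-1,3-dithian-2-yl]-5-[(1R,2S,5R)-menthyloxy]dihydrofuran-2(3H)-one F1 as carbinol epimers, whose configuration does not matter. Ionic deoxygenation of this p-alkoxybenzylic alcohol (Et3SiH, TFA, CH2Cl2, 0 °C) then removes the hydroxyl and gives 17.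

2. Step 9. Sulfur taken up by the nickel surface may poison it and leave O-debenzylation incomplete, giving mixtures of partly protected phenols; basic residues on the metal may also cause acetal exchange with ethanol (harmless, since any C5 alkoxy group is erased in step 10). The fallback sets out from 17 and returns at 19, with the two cleavages separated and given to different reagents. Radical desulfurisation (Bu3SnH in excess, AIBN, toluene, reflux) should stop at bis-benzyl ether 18, which is now isolated, and hydrogenolysis (H2, Pd/C, EtOAc–EtOH, rt) then frees both phenols to give 19. No compound outside the list arises on this detour (entry F0).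

3. Step 10. The transient aldehyde may epimerise at C4 in hydroxide before hydride reaches it, which would give some cis lactone, and the electron-rich phenoxides may suffer aerial oxidation. The fallback sets out from 19 and returns at 22, and avoids hydroxide. Aqueous acid hydrolysis of the pseudo-ester (2 M HCl, dioxane, 60 °C) releases menthol and gives (3R,4R)-5-hydroxy-4-(4-hydroxy-3,5-dimethoxybenzyl)-3-(4-hydroxy-3-methoxybenzyl)dihydrofuran-2(3H)-one F2 as C5 anomers. NaBH4 in EtOH at 0 °C, with no added base, then reduces F2 through its open aldehyde form (the anion of 20), and acidification closes hydroxy acid 21 to 22.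

**Further compounds**

F1 | step 8 | (3S,4R,5R)-3-[(4-benzyloxy-3-methoxyphenyl)(hydroxy)methyl]-4-[2-(4-benzyloxy-3,5-dimethoxyphenyl)-1,3-dithian-2-yl]-5-[(1R,2S,5R)-menthyloxy]dihydrofuran-2(3H)-one (carbinol epimers) | COc1cc(C(O)[C@H]2C(=O)O[C@@H](O[C@@H]3C[C@H](C)CC[C@H]3C(C)C)[C@@H]2C2(SCCCS2)c2cc(OC)c(OCc3ccccc3)c(OC)c2)ccc1OCc1ccccc1
F0 | step 9 | none | none
F2 | step 10 | (3R,4R)-5-hydroxy-4-(4-hydroxy-3,5-dimethoxybenzyl)-3-(4-hydroxy-3-methoxybenzyl)dihydrofuran-2(3H)-one (C5 anomers) | COc1cc(C[C@H]2C(=O)OC(O)[C@@H]2Cc2cc(OC)c(O)c(OC)c2)ccc1O
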